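Replace each curve by its mean, and the set-ups below reduce to a line of arithmetic.

| flask | substrate | coupling partner | second reagent | remark | time |
|---|---|---|---|---|---|
| Wednesday's | 49 mM | 1.2 equiv | 0.90 equiv | run made earlier |  |
| Friday's | 33 mM | 1.2 equiv | 0.90 equiv | run made earlier |  |
| Saturday's | 74 mM | 1.2 equiv | 0.90 equiv | run made earlier |  |
| Monday's | 49 mM | 1.8 equiv | 0.90 equiv | run made earlier |  |
| epsilon | 49 mM | 1.20 equiv | 0.900 equiv | a closed flask charged with all of it at once and left for 8.0 h | 8.0 h |
| beta | 49 mM (fed, over 6.40 h) | 1.20 equiv | 0.900 equiv | all but substrate at the start; substrate goes in evenly over 6.40 h, the run ends at 8.0 h | 8.0 h |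
| delta | 49 mM | 1.20 equiv | 0.900 equiv | a single well-mixed tank run continuously and read at steady state, 8.0 h in it on average |  |
| gamma | 49 mM | 1.20 equiv (fed, over 6.40 h) | 0.900 equiv | a stirred flask in which coupling partner is dosed at a steady rate over 6.40 h without added volume, worked up at 8.0 h | 8.0 h |

| run | time / h | intermediate / % | target / % |
|---|---|---|---|
| Wednesday's | 1.00 | 9.7 | 0 |
| Wednesday's | 2.00 | 13.0 | 3.3 |
| Wednesday's | 3.00 | 17.9 | 4.5 |
| Wednesday's | 4.00 | 22.4 | 5.9 |
| Wednesday's | 5.00 | 21.9 | 8.2 |
| Friday's | 0.667 | 4.4 | 0.3 |
| Friday's | 2.00 | 8.7 | 1.2 |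
| Friday's | 4.00 | 16.2 | 3.8 |
| Friday's | 6.00 | 20.7 | 7.5 |
| Friday's | 8.00 | 22.3 | 10.4 |
| Saturday's | 1.50 | 16.9 | 4.0 |
| Saturday's | 3.00 | 23.4 | 8.3 |
| Saturday's | 5.00 | 24.3 | 15.2 |
| Saturday's | 6.00 | 26.1 | 20.4 |
| Saturday's | 8.00 | 25.7 | 23.9 |
| Monday's | 0.667 | 7.1 | 0 |
| Monday's | 2.00 | 20.6 | 3.7 |
| Monday's | 4.00 | 28.6 | 8.7 |
| Monday's | 6.00 | 31.8 | 14.2 |
| Monday's | 8.00 | 35.4 | 21.7 |

(readings scatter by 1 percentage point)

- the stated concentrations are those of everything mixed, before any reaction; amounts are the same in each set-up
- the analysis behind the earlier runs scatters by 1 percentage point, standard deviation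
- the feed brings no volume worth counting
- the earlier runs were made in a closed, stirred flask

* the set-up with the highest amount of intermediate at the outlet or at the end, in percent of the substrate put in ("none" if the first two lie within 2 percentage points) (epsilon / beta / delta / gamma / none)
* amount of intermediate at the outlet or at the end, in percent of the substrate put in, epsilon
* amount of intermediate at the outlet or at the end, in percent of the substrate put in, beta
* amount of intermediate at the outlet or at the end, in percent of the substrate put in, delta
* amount of intermediate at the outlet or at the end, in percent of the substrate put in, gamma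

Each set-up stands at 49 mM, so we count in fractions of the substrate charged and lean on the runs at that concentration. Let X be the substrate consumed, read as intermediate plus target. In Wednesday's run it reaches 30.1% at 5.00 h. Monday's extra partner gives a higher sum at 4.00 h, 37.3% against 28.3%, so we take the first step as second order. Then X equals a clock K, times the time, times mean substrate, times mean partner, each mean being its start less half of X. Wednesday gives K = 0.0675 h⁻¹.

But that is one sum of two readings. Monday's last pair, by the same line, gives 0.0660 h⁻¹. And what does the mean itself cost? The exact second-order integral on Wednesday's sum gives 0.0693 h⁻¹, a shift of 2.67%, so we keep the mean.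

Dosing changes a mean. A reagent fed evenly over 6.40 h and left until 8.0 h has gone in, averaged over the run, to 0.600 of its charge, counted before any of it reacts: the mean fed fraction. With 0.540 as the clock over the run, we get X = 42.2% for epsilon, 26.8% for beta and 27.2% for gamma. The tank runs at its outlet levels, which gives 32.2% for delta.

The same line splits X. Wednesday's mean intermediate, 14.8%, gives the second clock 0.129 h⁻¹. Holding second reagent at its charge, we take intermediate as X divided by one plus 0.929 times s, where s is mean intermediate over final intermediate. Wednesday's run reads s = 0.675 at 5.00 h, which we carry over to epsilon at 8.0 h, the tank has one, and a straight rise under dosing has 0.5. We get 25.9% for epsilon, 18.3% for beta, 16.7% for delta and 18.6% for gamma. That straight rise is a guess, but even s = 0.3 lifts gamma to 21.3%, still lower than epsilon. We name epsilon.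

The forecast gave 26.8% for epsilon, 21.5% for beta, 18.8% for delta and 21.5% for gamma, and named epsilon, holding that under dosing “the bimolecular first step is starved”.

The flask gives 24.6% for epsilon, 19.7% for beta, 16.9% for delta and 20.7% for gamma, so epsilon stands highest.

    substrate + coupling partner → intermediate (k = 4.40 × 10⁻⁴ L mol⁻¹ s⁻¹)
    second reagent + intermediate → target (k = 8.40 × 10⁻⁴ L mol⁻¹ s⁻¹)
    target ⇌ isomer of the product (K = 0.340, k = 1.00 × 10⁻⁵ s⁻¹)
    coupling partner → decomposed reagent (k = 5.70 × 10⁻⁶ s⁻¹)

Isomer of the product reaches 1.52% in epsilon, and its making changes the intermediate there by nothing. Substrate ends at 58.2% in epsilon and 71.6% in beta. Taking 0.600 less half of the 28.4% consumed, we reckon beta's mean substrate over the run at 0.458 of its charge, lower than the 0.791 that the same rule gives epsilon.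

The numbers in the tables come from a simulation with constants of no real substance, and the scatter is random.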